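## Retrosynthetic overview

1. Feature (pterocarpan numbering): ring B is a chroman in which C6a lies between C6 (bonded to O5) and C11a (bonded to C11b of ring A). Cutting O5–C6 and C6a–C11a leaves two pieces. One is ring A as an o-quinone methide (C11a = methide CH2, O5 = carbonyl oxygen, ring E already fused at C1–O/C2–CH2). The other is a C6–C6a unit carrying ring D, that is, an arylacetaldehyde.
2. An amine-catalysed [4+2] of these partners builds ring B and fixes C6a. The lactol is taken to the isoflavan without any cation next to C6a. Ring C (O11–C11a) is closed last by hydride abstraction at C11a and capture by the ring D phenol, the cis fusion relaying C6a to C11a.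
3. The quinone methide precursor is an 8-(tosylmethyl)chroman-7-ol made from 2,4,6-trihydroxybenzaldehyde. Silylating O4 first makes the two remaining hydroxyls equivalent, so annulation of ring E with 3-methylbut-2-enal has one regiochemical outcome.
4. The arylacetaldehyde comes from 2-hydroxy-4-methoxybenzaldehyde by benzylation and one-carbon Wittig homologation.
5. Ring order: A and D are bought, then E, then B, then C.

Key step: step 9

Remark: the target SMILES decodes as the cis-fused (6aS,11aS) pterocarpan. The sense of induction in the key step is assumed from the usual steric-shielding model of diarylprolinol silyl ether enamines. Should it prove opposite, the (R)-catalyst is equally available.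

## Route

Step 1
Reactants: 1 2,4,6-trihydroxybenzaldehyde
Product: 2 2,6-dihydroxy-4-(triisopropylsilyloxy)benzaldehyde
Conditions: TIPSCl (1.0 equiv), imidazole (2 equiv), DMF, 0 °C
Reagents that add atoms: triisopropylsilyl chloride, CC(C)[Si](Cl)(C(C)C)C(C)C
Why: Chemoselective O-silylation: the C4 hydroxyl is the only one not flanked by, or hydrogen-bonded to, the formyl group, so one equivalent of the bulky chlorosilane should take it and leave a mirror-symmetric 2,6-diol.

Step 2
Reactants: 2 2,6-dihydroxy-4-(triisopropylsilyloxy)benzaldehyde; 3 3-methylbut-2-enal (1.2 equiv)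
Product: 5 7-hydroxy-2,2-dimethyl-5-(triisopropylsilyloxy)-2H-chromene-8-carbaldehyde, via dienone 4 (not isolated)
Conditions: pyridine, 110 °C, sealed tube
Reagents that add atoms: none
Why: Pyridine-mediated chromenylation (aldol-type C-alkylation of the phenol at C3 by the enal, dehydration to dienone 4, oxa-6π electrocyclisation) closes ring E; since O4 is silylated and the two free hydroxyls are equivalent, only the 8-formyl-7-hydroxy chromene can form, and near-stoichiometric enal limits a second annulation.

Step 3
Reactants: 5 7-hydroxy-2,2-dimethyl-5-(triisopropylsilyloxy)-2H-chromene-8-carbaldehyde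
Product: 6 7-hydroxy-2,2-dimethyl-5-(triisopropylsilyloxy)chroman-8-carbaldehyde
Conditions: H2 (1 atm), Pd/C, EtOAc, rt
Reagents that add atoms: none
Why: Heterogeneous catalytic hydrogenation saturates the cis-disubstituted styrene-type C3=C4 bond much faster than it touches the chelated, electron-rich aryl aldehyde or the silyl ether.

Step 4
Reactants: 6 7-hydroxy-2,2-dimethyl-5-(triisopropylsilyloxy)chroman-8-carbaldehyde
Product: 7 8-(hydroxymethyl)-2,2-dimethyl-5-(triisopropylsilyloxy)chroman-7-ol
Conditions: NaBH4, THF–EtOH, 0 °C; pH 7 buffer; used crude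
Reagents that add atoms: none
Why: Borohydride reduction of the aldehyde, with low temperature, short contact and a neutral quench to keep the ionisation-prone o-hydroxybenzyl alcohol from losing water before the next step.

Step 5
Reactants: 7 8-(hydroxymethyl)-2,2-dimethyl-5-(triisopropylsilyloxy)chroman-7-ol
Product: 8 2,2-dimethyl-8-[(4-methylphenyl)sulfonylmethyl]-5-(triisopropylsilyloxy)chroman-7-ol
Conditions: p-TolSO2H (1.5 equiv), CH2Cl2, 0 °C to rt
Reagents that add atoms: p-toluenesulfinic acid, Cc1ccc(cc1)S(=O)O
Why: Acid-promoted SN1-type exchange: the sulfinic acid ionises the benzylic alcohol to a cation stabilised by three ring oxygens and its soft sulfur end captures it, any O-bound sulfinate ester re-ionising so that the thermodynamically preferred sulfone accumulates.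

Step 6
Reactants: 9 2-hydroxy-4-methoxybenzaldehyde
Product: 10 2-(benzyloxy)-4-methoxybenzaldehyde
Conditions: BnBr, K2CO3, DMF, rt
Reagents that add atoms: benzyl bromide, BrCc1ccccc1
Why: Williamson ether synthesis on the only phenol, which masks the future O11 so that it cannot trap the lactol carbon after the key step.

Step 7
Reactants: 10 2-(benzyloxy)-4-methoxybenzaldehyde
Product: 11 2-(benzyloxy)-4-methoxy-1-(2-methoxyethenyl)benzene (E/Z mixture)
Conditions: [Ph3PCH2OMe]Cl, KOtBu, THF, 0 °C to rt
Reagents that add atoms: (methoxymethyl)triphenylphosphonium chloride, COC[P+](c1ccccc1)(c1ccccc1)c1ccccc1.[Cl-]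
Why: Wittig methoxymethylenation adds the one carbon that becomes C6; the alkene geometry is irrelevant because both isomers hydrolyse to the same aldehyde.

Step 8
Reactants: 11 2-(benzyloxy)-4-methoxy-1-(2-methoxyethenyl)benzene
Product: 12 2-[2-(benzyloxy)-4-methoxyphenyl]acetaldehyde
Conditions: 2 M aq HCl, THF, 40 °C; used promptly
Reagents that add atoms: water, O
Why: Acid hydrolysis of the enol ether (C-protonation, hemiacetal, loss of methanol) gives the arylacetaldehyde and leaves the benzyl and methyl aryl ethers untouched.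

Step 9
Reactants: 8 2,2-dimethyl-8-[(4-methylphenyl)sulfonylmethyl]-5-(triisopropylsilyloxy)chroman-7-ol; 12 2-[2-(benzyloxy)-4-methoxyphenyl]acetaldehyde (1.5 equiv)
Product: 15 (9S)-9-[2-(benzyloxy)-4-methoxyphenyl]-2,2-dimethyl-5-(triisopropylsilyloxy)-3,4,9,10-tetrahydro-2H,8H-pyrano[2,3-f]chromen-8-ol (the (3S)-isoflavan-2-ol lactol as an anomeric mixture), via o-quinone methide 13 (not isolated), via E-enamine 14 (not isolated)
Conditions: (S)-α,α-diphenylprolinol trimethylsilyl ether (20 mol %), Na2CO3 (1.5 equiv), CH2Cl2, 0 °C, slow addition of 8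
Reagents that add atoms: none
Why: Carbonate deprotonates the C7 phenol of 8 and the phenoxide expels p-toluenesulfinate (1,4-elimination) to give o-quinone methide 13, whose methide carbon is tempered by the ring E oxygen (ortho) and the silyloxy group (para), while 12 condenses with the secondary amine to the E-enamine 14. The nucleophilic enamine carbon (future C6a) adds in Michael fashion to the methide CH2 (future C11a), ring A re-aromatises, and the freed phenoxide O5 closes ring B by 6-exo-trig addition to the iminium carbon (future C6); hydrolysis by the water of enamine formation returns the catalyst and gives lactol 15. The closest known reaction type is the secondary-amine-catalysed formal inverse-electron-demand oxa-[4+2] annulation of enolisable aldehydes with o-quinone methides released by base from 2-(sulfonylalkyl)phenols, which gives chroman-2-ols. C6a is the only lasting stereocentre: the CPh2(OSiMe3) arm of the (S)-catalyst blocks one face of the s-trans E-enamine, so the methide should bond to the open face and give the (3S)-isoflavan configuration (9S in the systematic name), whereas the anomeric carbon is a mixture that disappears in step 10. Regiochemistry follows from polarity (enamine carbon to methide carbon, phenoxide to iminium carbon) and from 8 having a single free hydroxyl ortho to the sulfonylmethyl group, so only one quinone methide can form. Chemoselectivity against dimerisation of 13 or C-alkylation of a second ring A is sought by slow addition of 8 to an excess of 12, and closure to the lactol takes the α-aryl aldehyde out of enolisation equilibria.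

Step 10
Reactants: 15 the (3S)-isoflavan-2-ol lactol
Product: 16 (2S)-2-[2-(benzyloxy)-4-methoxyphenyl]-3-[7-hydroxy-2,2-dimethyl-5-(triisopropylsilyloxy)chroman-8-yl]propan-1-ol
Conditions: NaBH4, THF–MeOH, 0 °C
Reagents that add atoms: none
Why: Borohydride reduction through the ring-opened hydroxy-aldehyde tautomer removes the enolisable carbonyl quickly; a silane/Lewis acid reduction is deliberately avoided because its oxocarbenium ion could lose or shift the C6a hydrogen, which is benzylic to the dialkoxyaryl ring D, and so erode the stereocentre.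

Step 11
Reactants: 16 (2S)-2-[2-(benzyloxy)-4-methoxyphenyl]-3-[7-hydroxy-2,2-dimethyl-5-(triisopropylsilyloxy)chroman-8-yl]propan-1-ol
Product: 17 (9S)-9-[2-(benzyloxy)-4-methoxyphenyl]-2,2-dimethyl-5-(triisopropylsilyloxy)-3,4,9,10-tetrahydro-2H,8H-pyrano[2,3-f]chromene (the (3S)-isoflavan)
Conditions: PPh3, DIAD, THF, 0 °C to rt
Reagents that add atoms: none
Why: Intramolecular Mitsunobu etherification (6-exo-tet): the only free phenol, O5, displaces the activated primary alcohol at C6 and re-forms the O5–C6 bond of ring B without touching C6a.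

Step 12
Reactants: 17 the (3S)-isoflavan benzyl ether
Product: 18 2-[(9S)-2,2-dimethyl-5-(triisopropylsilyloxy)-3,4,9,10-tetrahydro-2H,8H-pyrano[2,3-f]chromen-9-yl]-5-methoxyphenol
Conditions: H2 (1 atm), Pd/C, EtOAc–EtOH, rt
Reagents that add atoms: none
Why: Catalytic hydrogenolysis cleaves the only benzylic C–O bond present, the benzyl ether, and frees the ring D phenol; the silyl ether and both chroman rings are inert.

Step 13
Reactants: 18 2-[(9S)-2,2-dimethyl-5-(triisopropylsilyloxy)-3,4,9,10-tetrahydro-2H,8H-pyrano[2,3-f]chromen-9-yl]-5-methoxyphenol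
Product: 19 (6aS,11aS)-9-methoxy-3-(triisopropylsilyloxy)pterocarpan carrying the 2,2-dimethyl-3,4-dihydro-2H-pyran ring E at C1 (O) and C2 (CH2)
Conditions: DDQ (1.05 equiv), 4 Å MS, CH2Cl2, 0 °C
Reagents that add atoms: none
Why: This is the known DDQ oxidative cyclisation of 2'-hydroxyisoflavans to pterocarpans: hydride is abstracted from C11a (cation stabilised by O5, the ring E oxygen and the silyloxy group) and the phenol tethered at C6a captures the planar cation by 5-exo-trig closure on the only face that gives a cis B/C fusion, so (6aS) dictates (11aS), while one equivalent of oxidant at 0 °C and the bulky peri silyl ether beside the ring E CH2 are meant to hold back dehydrogenation of ring E.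

Step 14
Reactants: 19 the TIPS-protected (6aS,11aS)-pterocarpan
Product: 20 CNP0207547.1, (6aS,11aS)-3-hydroxy-9-methoxypterocarpan carrying the 2,2-dimethyl-3,4-dihydro-2H-pyran ring E at C1 (O) and C2 (CH2)
Conditions: Bu4NF (1.1 equiv), AcOH (1.1 equiv), THF, 0 °C
Reagents that add atoms: none
Why: Fluoride-induced desilylation of the aryl silyl ether; the acetic acid buffer keeps the C3 phenoxide, which is para to C11a, from expelling O11, and any such opening would in any case re-close only to the cis ring fusion.

## Compound list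

1 | 2,4,6-trihydroxybenzaldehyde | O=Cc1c(O)cc(O)cc1O | starting material
2 | 2,6-dihydroxy-4-(triisopropylsilyloxy)benzaldehyde | O=Cc1c(O)cc(O[Si](C(C)C)(C(C)C)C(C)C)cc1O | intermediate
3 | 3-methylbut-2-enal | CC(C)=CC=O | starting material
4 | 2-hydroxy-5-(3-methylbut-2-enylidene)-6-oxo-4-(triisopropylsilyloxy)cyclohexa-1,3-diene-1-carbaldehyde (dienone, not isolated) | O=CC1=C(O)C=C(O[Si](C(C)C)(C(C)C)C(C)C)C(=CC=C(C)C)C1=O | intermediate
5 | 7-hydroxy-2,2-dimethyl-5-(triisopropylsilyloxy)-2H-chromene-8-carbaldehyde | O=Cc1c(O)cc(O[Si](C(C)C)(C(C)C)C(C)C)c2C=CC(C)(C)Oc12 | intermediate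
6 | 7-hydroxy-2,2-dimethyl-5-(triisopropylsilyloxy)chroman-8-carbaldehyde | O=Cc1c(O)cc(O[Si](C(C)C)(C(C)C)C(C)C)c2CCC(C)(C)Oc12 | intermediate
7 | 8-(hydroxymethyl)-2,2-dimethyl-5-(triisopropylsilyloxy)chroman-7-ol | OCc1c(O)cc(O[Si](C(C)C)(C(C)C)C(C)C)c2CCC(C)(C)Oc12 | intermediate
8 | 2,2-dimethyl-8-[(4-methylphenyl)sulfonylmethyl]-5-(triisopropylsilyloxy)chroman-7-ol | Cc1ccc(cc1)S(=O)(=O)Cc1c(O)cc(O[Si](C(C)C)(C(C)C)C(C)C)c2CCC(C)(C)Oc12 | intermediate
9 | 2-hydroxy-4-methoxybenzaldehyde | COc1ccc(C=O)c(O)c1 | starting material
10 | 2-(benzyloxy)-4-methoxybenzaldehyde | COc1ccc(C=O)c(OCc2ccccc2)c1 | intermediate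
11 | 2-(benzyloxy)-4-methoxy-1-(2-methoxyethenyl)benzene (E/Z mixture) | COC=Cc1ccc(OC)cc1OCc1ccccc1 | intermediate
12 | 2-[2-(benzyloxy)-4-methoxyphenyl]acetaldehyde | COc1ccc(CC=O)c(OCc2ccccc2)c1 | intermediate
13 | 2,2-dimethyl-8-methylidene-5-(triisopropylsilyloxy)-3,4-dihydro-2H-chromen-7(8H)-one (o-quinone methide, not isolated) | C=C1C(=O)C=C(O[Si](C(C)C)(C(C)C)C(C)C)C2=C1OC(C)(C)CC2 | intermediate
14 | (S)-1-{(E)-2-[2-(benzyloxy)-4-methoxyphenyl]ethenyl}-2-[diphenyl(trimethylsilyloxy)methyl]pyrrolidine (enamine, not isolated) | C[Si](C)(C)OC(c1ccccc1)(c1ccccc1)[C@@H]1CCCN1/C=C/c1ccc(OC)cc1OCc1ccccc1 | intermediate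
15 | (9S)-9-[2-(benzyloxy)-4-methoxyphenyl]-2,2-dimethyl-5-(triisopropylsilyloxy)-3,4,9,10-tetrahydro-2H,8H-pyrano[2,3-f]chromen-8-ol (anomeric mixture) | COc1ccc(c(OCc2ccccc2)c1)[C@@H]1Cc2c(cc(O[Si](C(C)C)(C(C)C)C(C)C)c3CCC(C)(C)Oc23)OC1O | intermediate
16 | (2S)-2-[2-(benzyloxy)-4-methoxyphenyl]-3-[7-hydroxy-2,2-dimethyl-5-(triisopropylsilyloxy)chroman-8-yl]propan-1-ol | COc1ccc(c(OCc2ccccc2)c1)[C@@H](CO)Cc1c(O)cc(O[Si](C(C)C)(C(C)C)C(C)C)c2CCC(C)(C)Oc12 | intermediate
17 | (9S)-9-[2-(benzyloxy)-4-methoxyphenyl]-2,2-dimethyl-5-(triisopropylsilyloxy)-3,4,9,10-tetrahydro-2H,8H-pyrano[2,3-f]chromene | COc1ccc(c(OCc2ccccc2)c1)[C@@H]1Cc2c(cc(O[Si](C(C)C)(C(C)C)C(C)C)c3CCC(C)(C)Oc23)OC1 | intermediate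
18 | 2-[(9S)-2,2-dimethyl-5-(triisopropylsilyloxy)-3,4,9,10-tetrahydro-2H,8H-pyrano[2,3-f]chromen-9-yl]-5-methoxyphenol | COc1ccc(c(O)c1)[C@@H]1Cc2c(cc(O[Si](C(C)C)(C(C)C)C(C)C)c3CCC(C)(C)Oc23)OC1 | intermediate
19 | (6aS,11aS)-9-methoxy-3-(triisopropylsilyloxy)pterocarpan with the 2,2-dimethyldihydropyran ring E at C1 (O)/C2 (CH2) | COc1ccc2c(c1)O[C@@H]1c3c(cc(O[Si](C(C)C)(C(C)C)C(C)C)c4c3OC(C)(C)CC4)OC[C@H]21 | intermediate
20 | CNP0207547.1, (6aS,11aS)-3-hydroxy-9-methoxypterocarpan with the 2,2-dimethyldihydropyran ring E at C1 (O)/C2 (CH2) | COc1ccc2c(c1)O[C@@H]1c3c(cc(O)c4c3OC(C)(C)CC4)OC[C@H]21 | target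

## Step count and risks

Total steps: 14. Longest linear sequence: 11 steps (steps 1–5 and 9–14).

**Risk 1, step 9.**
- What may go wrong: the unsubstituted methide may be consumed faster than the catalytic amount of enamine can intercept it, by self-dimerisation, by C-alkylation of the free ring A position of another molecule, or by N-alkylation of the catalyst. The α-aryl stereocentre may also erode through the ring-opened form of the product.
- Fallback: the catalytic enamine is replaced by a stoichiometric auxiliary-bound enolate. It sets out from 12 and 8 and rejoins the route at 16.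
- Aldehyde 12 is taken by Pinnick oxidation (NaClO2, NaH2PO4, 2-methylbut-2-ene, t-BuOH–H2O) to 2-[2-(benzyloxy)-4-methoxyphenyl]acetic acid F1.
- Its pivalic mixed anhydride (PivCl, Et3N) acylates lithiated (S)-4-benzyl-1,3-oxazolidin-2-one to give the N-arylacetyl imide F2.
- Two equivalents of the sodium Z-enolate of F2 (NaN(SiMe3)2, THF, −78 °C) are treated with 8. The first equivalent acts as base and releases 13. The second adds to the methide carbon from the face opposite the benzyl group and gives the (2S)-alkylated imide F3.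
- LiBH4 in THF–MeOH then removes the auxiliary reductively, and would also reduce any lactone formed by acyl transfer to the phenoxide, delivering diol 16.

**Risk 2, step 13.**
- What may go wrong: hydride abstraction at the ring E benzylic CH2, which is activated by the same three oxygens as C11a, may compete and dehydrogenate ring E. Proton loss from C6a of the C11a cation would also cost material and stereochemical integrity.
- Fallback: instead of contending for site selectivity, both positions are oxidised and ring E is repaired. It sets out from 18 and rejoins at 19.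
- A little over two equivalents of DDQ take 18 to the ring E chromene pterocarpan F4.
- Its styrene-type C=C is then saturated with diimide (TsNHNH2, NaOAc, aq DME, reflux), a reductant that cannot hydrogenolyse the benzylic C11a–O11 bond, to give 19.

**Risk 3, step 5.**
- What may go wrong: the very electron-rich o-hydroxybenzyl alcohol 7 may ionise and condense with itself before sulfinate capture. The sulfone may also revert on handling.
- Fallback: the benzylic alcohol is avoided altogether. It sets out from 6 and rejoins at 13 within step 9.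
- Reductive amination of 6 (Me2NH, NaBH(OAc)3, 1,2-dichloroethane) gives the hydrogen-bond-stabilised Mannich-type base F5.
- Methyl iodide in Et2O quaternises F5 to the trimethylammonium iodide F6.
- Under the carbonate base of step 9, F6 loses trimethylamine and releases the same o-quinone methide 13, which is carried on to 15 as in the main route.

Further compounds
F1 | step 9 | 2-[2-(benzyloxy)-4-methoxyphenyl]acetic acid | COc1ccc(CC(=O)O)c(OCc2ccccc2)c1
F2 | step 9 | (4S)-4-benzyl-3-{[2-(benzyloxy)-4-methoxyphenyl]acetyl}-1,3-oxazolidin-2-one | COc1ccc(CC(=O)N2[C@@H](Cc3ccccc3)COC2=O)c(OCc2ccccc2)c1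
F3 | step 9 | (4S)-4-benzyl-3-{(2S)-2-[2-(benzyloxy)-4-methoxyphenyl]-3-[7-hydroxy-2,2-dimethyl-5-(triisopropylsilyloxy)chroman-8-yl]propanoyl}-1,3-oxazolidin-2-one | COc1ccc(c(OCc2ccccc2)c1)[C@@H](C(=O)N1[C@@H](Cc2ccccc2)COC1=O)Cc1c(O)cc(O[Si](C(C)C)(C(C)C)C(C)C)c2CCC(C)(C)Oc12
F4 | step 13 | (6aS,11aS)-9-methoxy-3-(triisopropylsilyloxy)pterocarpan with a 2,2-dimethyl-2H-pyran (chromene) ring E at C1 (O)/C2 (CH=) | COc1ccc2c(c1)O[C@@H]1c3c(cc(O[Si](C(C)C)(C(C)C)C(C)C)c4c3OC(C)(C)C=C4)OC[C@H]21
F5 | step 5 | 8-[(dimethylamino)methyl]-2,2-dimethyl-5-(triisopropylsilyloxy)chroman-7-ol | CN(C)Cc1c(O)cc(O[Si](C(C)C)(C(C)C)C(C)C)c2CCC(C)(C)Oc12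
F6 | step 5 | [7-hydroxy-2,2-dimethyl-5-(triisopropylsilyloxy)chroman-8-yl]-N,N,N-trimethylmethanaminium iodide | C[N+](C)(C)Cc1c(O)cc(O[Si](C(C)C)(C(C)C)C(C)C)c2CCC(C)(C)Oc12.[I-]
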